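**Retrosynthetic overview**

- Last step is global O-debenzylation. The interflavan C4–C8 bond is cut into a C4-alkoxy tri-O-benzyl-epiafzelechin electrophile (upper unit) and tetra-O-benzyl-(−)-epicatechin (lower unit, one step from the natural product).
- In the upper unit, the C4 oxygen comes from benzylic oxidation, the cis C3 carbinol from hydride reduction of a flavan-3-one, and the C3 oxygen from hydroboration of a flav-3-ene.
- Key step: ring C of the upper unit is closed by oxa-6π electrocyclization of a vinyl o-quinone methide, made by carbonyl reduction and dehydration of a 2'-hydroxychalcone (aldol condensation of an acetophenone with a benzaldehyde).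
- Ring order: rings A and B of the upper unit are bought as arenes, ring C is formed by the electrocyclization, and the three rings of the lower unit arrive intact with their two stereocentres.
- Stereochemistry: upper C3 follows C2 and upper C4 follows C3. The upper unit is made racemic, so union with the single-enantiomer lower unit gives two diastereomers in about equal amount, and the wanted one is isolated by chromatography (at most half of the upper unit is used).

Assumption: compounds 1, 2 and 14 are taken as commercial; compounds 3, 5 and 7–13 are racemic, and where the SMILES of a racemate carries descriptors it shows the enantiomer that ends up in the target.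

**Route**

Step 1
Reactants: 1 1-[2,4-bis(benzyloxy)-6-hydroxyphenyl]ethan-1-one; 2 4-(benzyloxy)benzaldehyde
Product: 4 (E)-1-[2,4-bis(benzyloxy)-6-hydroxyphenyl]-3-[4-(benzyloxy)phenyl]prop-2-en-1-one, via aldol adduct 3 (not isolated)
Conditions: KOH (50% aq.), EtOH/THF, rt, 48 h
Reagents that add atoms: none
Why: Claisen–Schmidt (crossed aldol) condensation of the methyl ketone enolate with the non-enolisable aldehyde, followed by E1cB dehydration to the conjugated E-enone; no stereocentre remains.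

Step 2
Reactants: 4 (E)-1-[2,4-bis(benzyloxy)-6-hydroxyphenyl]-3-[4-(benzyloxy)phenyl]prop-2-en-1-one
Product: 7 (±)-5,7-bis(benzyloxy)-2-[4-(benzyloxy)phenyl]-2H-chromene, via allylic alcohol 5 (not isolated), via vinyl o-quinone methide 6 (not isolated)
Conditions: NaBH4, CeCl3·7H2O, MeOH/THF, 0 °C; then AcOH (cat.), toluene, 60 °C
Reagents that add atoms: none
Why: Luche 1,2-reduction gives the 2-hydroxybenzylic allylic alcohol, acid-induced loss of water gives the vinyl o-quinone methide, and its thermal disrotatory oxa-6π electrocyclization closes ring C and restores the aromaticity of ring A; C2 is formed here without bias, i.e. as the racemate.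

Step 3
Reactants: 7 (±)-5,7-bis(benzyloxy)-2-[4-(benzyloxy)phenyl]-2H-chromene
Product: 9 (±)-(2R*,3S*)-5,7-bis(benzyloxy)-2-[4-(benzyloxy)phenyl]chroman-3-ol (2,3-trans), via C3 alkylborane 8 (not isolated)
Conditions: BH3·THF, THF, 0 °C to rt; then NaOH, H2O2, 0 °C
Reagents that add atoms: hydrogen peroxide, OO
Why: hydroboration–oxidation, in which boron adds syn to the styrene-type C3=C4 bond at C3 (away from the aryl-bearing C4) on the face opposite the C2 aryl group and is replaced by OH with retention, so the C3 hydroxyl is trans to C2.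

Step 4
Reactants: 9 (±)-(2R*,3S*)-5,7-bis(benzyloxy)-2-[4-(benzyloxy)phenyl]chroman-3-ol
Product: 10 (±)-5,7-bis(benzyloxy)-2-[4-(benzyloxy)phenyl]chroman-3-one
Conditions: Dess–Martin periodinane, wet CH2Cl2, rt
Reagents that add atoms: none
Why: Dess–Martin oxidation of the secondary alcohol under neutral conditions, which the sensitive α-aryloxy ketone tolerates; the C3 centre is erased on purpose so that it can be reset cis.

Step 5
Reactants: 10 (±)-5,7-bis(benzyloxy)-2-[4-(benzyloxy)phenyl]chroman-3-one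
Product: 11 (±)-(2R*,3R*)-5,7-bis(benzyloxy)-2-[4-(benzyloxy)phenyl]chroman-3-ol (2,3-cis; racemic 5,7,4'-tri-O-benzylepiafzelechin)
Conditions: LiBH(s-Bu)3, LiBr, THF, −78 °C; then H2O
Reagents that add atoms: none
Why: the bulky trialkylborohydride reduces the ketone from the face opposite the C2 aryl group (1,2-substrate control), which places the new C3 hydroxyl cis to the aryl group.

Step 6
Reactants: 11 (±)-(2R*,3R*)-5,7-bis(benzyloxy)-2-[4-(benzyloxy)phenyl]chroman-3-ol
Product: 13 (±)-(2R*,3R*,4S*)-5,7-bis(benzyloxy)-2-[4-(benzyloxy)phenyl]-4-(2-ethoxyethoxy)chroman-3-ol, via C4 benzylic cation 12 (not isolated)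
Conditions: DDQ, HOCH2CH2OEt, CH2Cl2, rt
Reagents that add atoms: 2-ethoxyethanol, CCOCCO
Why: DDQ benzylic oxidation, in which hydride is abstracted from C4 (the position conjugated to the trioxygenated ring A) and the cation is trapped by the alcohol anti to the C3 hydroxyl; this C4 centre is only a placeholder because the ether is exchanged for the aryl group in step 8.

Step 7
Reactants: 14 (−)-epicatechin
Product: 15 5,7,3',4'-tetra-O-benzyl-(−)-epicatechin
Conditions: BnBr, K2CO3, DMF, 0 °C to rt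
Reagents that add atoms: benzyl bromide, BrCc1ccccc1
Why: Williamson etherification of the four phenols, the aliphatic C3 hydroxyl being too weakly acidic to react with K2CO3; both bought stereocentres (2R,3R) are untouched.

Step 8
Reactants: 13 (±)-(2R*,3R*,4S*)-5,7-bis(benzyloxy)-2-[4-(benzyloxy)phenyl]-4-(2-ethoxyethoxy)chroman-3-ol; 15 5,7,3',4'-tetra-O-benzyl-(−)-epicatechin (4 equiv, excess recovered)
Product: 16 5,7,4'-tri-O-benzyl-(−)-epiafzelechin-(4β→8)-5,7,3',4'-tetra-O-benzyl-(−)-epicatechin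
Conditions: TMSOTf (cat.), CH2Cl2, −78 °C; then SiO2 chromatography
Reagents that add atoms: none
Why: TMSOTf turns the C4 2-ethoxyethoxy group into a leaving group and the free C8 of 15 replaces it in an SN1-type Friedel–Crafts flavan-4-yl arylation (the same benzylic cation chemistry as in step 6), entering anti to the C3 hydroxyl, so C4 is set 3,4-trans by C3 while the lower unit keeps the (2R,3R) centres of 14; as 13 is racemic, the dimer with the mirror-image upper unit forms in about equal amount and is removed by chromatography as a diastereomer.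

Step 9
Reactants: 16 5,7,4'-tri-O-benzyl-(−)-epiafzelechin-(4β→8)-5,7,3',4'-tetra-O-benzyl-(−)-epicatechin
Product: 17 (−)-epiafzelechin-(4β→8)-(−)-epicatechin
Conditions: H2 (1 atm), Pd(OH)2/C, THF/MeOH/H2O, rt
Reagents that add atoms: none
Why: hydrogenolysis of the seven benzyl ethers under neutral conditions, which leaves the acid-labile interflavan bond and all five stereocentres untouched.

**Compound list**

1 | 1-[2,4-bis(benzyloxy)-6-hydroxyphenyl]ethan-1-one | CC(=O)c1c(O)cc(OCc2ccccc2)cc1OCc1ccccc1 | starting material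
2 | 4-(benzyloxy)benzaldehyde | O=Cc1ccc(OCc2ccccc2)cc1 | starting material
3 | (±)-1-[2,4-bis(benzyloxy)-6-hydroxyphenyl]-3-[4-(benzyloxy)phenyl]-3-hydroxypropan-1-one | O=C(CC(O)c1ccc(OCc2ccccc2)cc1)c1c(O)cc(OCc2ccccc2)cc1OCc1ccccc1 | intermediate
4 | (E)-1-[2,4-bis(benzyloxy)-6-hydroxyphenyl]-3-[4-(benzyloxy)phenyl]prop-2-en-1-one | O=C(/C=C/c1ccc(OCc2ccccc2)cc1)c1c(O)cc(OCc2ccccc2)cc1OCc1ccccc1 | intermediate
5 | (±)-(E)-3,5-bis(benzyloxy)-2-{3-[4-(benzyloxy)phenyl]-1-hydroxyprop-2-en-1-yl}phenol | OC(/C=C/c1ccc(OCc2ccccc2)cc1)c1c(O)cc(OCc2ccccc2)cc1OCc1ccccc1 | intermediate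
6 | (6Z)-3,5-bis(benzyloxy)-6-{(2E)-3-[4-(benzyloxy)phenyl]prop-2-en-1-ylidene}cyclohexa-2,4-dien-1-one (styryl arm cis to C=O) | O=C1C=C(OCc2ccccc2)C=C(OCc2ccccc2)/C1=C/C=C/c1ccc(OCc2ccccc2)cc1 | intermediate
7 | (±)-5,7-bis(benzyloxy)-2-[4-(benzyloxy)phenyl]-2H-chromene, (2S) drawn | C(c1ccccc1)Oc1ccc([C@H]2Oc3cc(OCc4ccccc4)cc(OCc4ccccc4)c3C=C2)cc1 | intermediate
8 | (±)-[5,7-bis(benzyloxy)-2-[4-(benzyloxy)phenyl]chroman-3-yl]borane, 2,3-trans, (2S,3S) drawn | C(c1ccccc1)Oc1ccc([C@H]2Oc3cc(OCc4ccccc4)cc(OCc4ccccc4)c3C[C@@H]2B)cc1 | intermediate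
9 | (±)-(2R*,3S*)-5,7-bis(benzyloxy)-2-[4-(benzyloxy)phenyl]chroman-3-ol, 2,3-trans, (2R,3S) drawn | C(c1ccccc1)Oc1ccc([C@H]2Oc3cc(OCc4ccccc4)cc(OCc4ccccc4)c3C[C@@H]2O)cc1 | intermediate
10 | (±)-5,7-bis(benzyloxy)-2-[4-(benzyloxy)phenyl]chroman-3-one, (2R) drawn | C(c1ccccc1)Oc1ccc([C@H]2Oc3cc(OCc4ccccc4)cc(OCc4ccccc4)c3CC2=O)cc1 | intermediate
11 | (±)-(2R*,3R*)-5,7-bis(benzyloxy)-2-[4-(benzyloxy)phenyl]chroman-3-ol, 2,3-cis, (2R,3R) drawn | C(c1ccccc1)Oc1ccc([C@H]2Oc3cc(OCc4ccccc4)cc(OCc4ccccc4)c3C[C@H]2O)cc1 | intermediate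
12 | (±)-(2R*,3R*)-5,7-bis(benzyloxy)-2-[4-(benzyloxy)phenyl]-3-hydroxychroman-4-ylium (C4 benzylic cation), (2R,3R) drawn | C(c1ccccc1)Oc1ccc([C@H]2Oc3cc(OCc4ccccc4)cc(OCc4ccccc4)c3[CH+][C@H]2O)cc1 | intermediate
13 | (±)-(2R*,3R*,4S*)-5,7-bis(benzyloxy)-2-[4-(benzyloxy)phenyl]-4-(2-ethoxyethoxy)chroman-3-ol, (2R,3R,4S) drawn | C(c1ccccc1)Oc1ccc([C@H]2Oc3cc(OCc4ccccc4)cc(OCc4ccccc4)c3[C@H](OCCOCC)[C@H]2O)cc1 | intermediate
14 | (−)-epicatechin, (2R,3R)-2-(3,4-dihydroxyphenyl)chroman-3,5,7-triol | Oc1cc(O)c2c(c1)O[C@H](c1ccc(O)c(O)c1)[C@H](O)C2 | starting material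
15 | 5,7,3',4'-tetra-O-benzyl-(−)-epicatechin, (2R,3R) | C(c1ccccc1)Oc1cc(OCc3ccccc3)c2c(c1)O[C@H](c1ccc(OCc3ccccc3)c(OCc3ccccc3)c1)[C@H](O)C2 | intermediate
16 | 5,7,4'-tri-O-benzyl-(−)-epiafzelechin-(4β→8)-5,7,3',4'-tetra-O-benzyl-(−)-epicatechin, upper (2R,3R,4R), lower (2R,3R) | C(c1ccccc1)Oc1ccc([C@H]2Oc3cc(OCc4ccccc4)cc(OCc4ccccc4)c3[C@H](c3c(OCc4ccccc4)cc(OCc4ccccc4)c4c3O[C@H](c3ccc(OCc5ccccc5)c(OCc5ccccc5)c3)[C@H](O)C4)[C@H]2O)cc1 | intermediate
17 | (−)-epiafzelechin-(4β→8)-(−)-epicatechin, upper (2R,3R,4R), lower (2R,3R) | Oc1ccc([C@H]2Oc3cc(O)cc(O)c3[C@H](c3c(O)cc(O)c4c3O[C@H](c3ccc(O)c(O)c3)[C@H](O)C4)[C@H]2O)cc1 | target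

**Step count and risks**

Total step count: 9. Longest linear sequence: 8 steps (steps 1–6, 8 and 9, from compound 1).

Steps most likely to fail:

Step 8. The free C3 hydroxyl of 13 can compete as a nucleophile, giving oligomers. Some C6 attack is also possible. The two diastereomeric dimers must be separated, which caps the yield at half of 13. The fallback sets out from 13. Acetylation (Ac2O, pyridine) gives (±)-(2R*,3R*,4S*)-5,7-bis(benzyloxy)-2-[4-(benzyloxy)phenyl]-4-(2-ethoxyethoxy)chroman-3-yl acetate F4. TMSOTf-promoted coupling of F4 with 15 is then assisted by the neighbouring acetate, which blocks self-condensation and shields the face cis to it. After chromatography this gives 3-O-acetyl-5,7,4'-tri-O-benzyl-(−)-epiafzelechin-(4β→8)-5,7,3',4'-tetra-O-benzyl-(−)-epicatechin F5, with its diastereomer removed at this stage. Methanolysis (K2CO3, MeOH/THF) removes the acetate and the route is rejoined at 16.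

Step 2. The reduction may overshoot by conjugate reduction of the chalcone or of the quinone methide, or the chalcone may close to the flavanone. The fallback sets out from 2. A Wittig reaction with Ph3P=CHCHO (toluene, 80 °C) gives (E)-3-[4-(benzyloxy)phenyl]prop-2-enal F1. Heating F1 with commercial 3,5-bis(benzyloxy)phenol (Oc1cc(OCc2ccccc2)cc(OCc2ccccc2)c1), PhB(OH)2 and a little AcOH in toluene gives (±)-5,7-bis(benzyloxy)-4-{(E)-2-[4-(benzyloxy)phenyl]ethenyl}-2-phenyl-4H-1,3,2-benzodioxaborinine F2. F2 fragments in the same pot to the o-quinone methide 6, which electrocyclizes, so the route is rejoined at 7.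

Step 3. Part of the boron may add at C4, and a C3 borane β to the ring oxygen can fragment. The fallback sets out from 7. Dimethyldioxirane (acetone, −20 °C) epoxidises the C3=C4 bond anti to the C2 aryl group to give (±)-5,7-bis(benzyloxy)-2-[4-(benzyloxy)phenyl]-3,4-epoxychroman F3. ZnI2 (cat.) then triggers a Meinwald rearrangement (C4 ionisation, 1,2-hydride shift) that delivers ketone 10, where the route is rejoined with step 4 saved.

**Further compounds**

F1 | step 2 | (E)-3-[4-(benzyloxy)phenyl]prop-2-enal | O=C/C=C/c1ccc(OCc2ccccc2)cc1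
F2 | step 2 | (±)-5,7-bis(benzyloxy)-4-{(E)-2-[4-(benzyloxy)phenyl]ethenyl}-2-phenyl-4H-1,3,2-benzodioxaborinine | B1(c2ccccc2)Oc2cc(OCc3ccccc3)cc(OCc3ccccc3)c2C(/C=C/c2ccc(OCc3ccccc3)cc2)O1
F3 | step 3 | (±)-5,7-bis(benzyloxy)-2-[4-(benzyloxy)phenyl]-3,4-epoxychroman, epoxide trans to the C2 aryl group | C(c1ccccc1)Oc1ccc([C@H]2Oc3cc(OCc4ccccc4)cc(OCc4ccccc4)c3[C@@H]4O[C@@H]42)cc1
F4 | step 8 | (±)-(2R*,3R*,4S*)-5,7-bis(benzyloxy)-2-[4-(benzyloxy)phenyl]-4-(2-ethoxyethoxy)chroman-3-yl acetate | C(c1ccccc1)Oc1ccc([C@H]2Oc3cc(OCc4ccccc4)cc(OCc4ccccc4)c3[C@H](OCCOCC)[C@H]2OC(C)=O)cc1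
F5 | step 8 | 3-O-acetyl-5,7,4'-tri-O-benzyl-(−)-epiafzelechin-(4β→8)-5,7,3',4'-tetra-O-benzyl-(−)-epicatechin | C(c1ccccc1)Oc1ccc([C@H]2Oc3cc(OCc4ccccc4)cc(OCc4ccccc4)c3[C@H](c3c(OCc4ccccc4)cc(OCc4ccccc4)c4c3O[C@H](c3ccc(OCc5ccccc5)c(OCc5ccccc5)c3)[C@H](O)C4)[C@H]2OC(C)=O)cc1
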